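30.4% of the left-handed substrate and 74.2% of the right-handed substrate were the fractions left at the last red reading, 40.0 min, if each product came from its own hand. From them I took the apparent selectivity factor, the logarithm of the first fraction left over that of the second, 3.99, as a reading at 70 °C with its scatter.

| flask | left-handed substrate | right-handed substrate | solid reagent | temperature | remark | time |
|---|---|---|---|---|---|---|
| red | 1.2 M | 1.2 M | 1.6 M | 70 °C | run made earlier |  |
| Friday's | 0.80 M | 0.80 M | 1.60 M | 70 °C |  | 2.0 h |
| Wednesday's | 0.80 M | 0.80 M | 1.60 M |  | at 40 °C until 80 min, from then on at 70 °C | 2.0 h |
| Monday's | 0.80 M | 0.80 M | 1.60 M | 40 °C |  | 2.0 h |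

red run (percent of the left-handed substrate and right-handed substrate together charged)

| time / min | left-handed product / % | right-handed product / % |
|---|---|---|
| 5.00 | 3.4 | 0 |
| 10.0 | 7.5 | 4.0 |
| 15.0 | 12.5 | 5.3 |
| 20.0 | 16.4 | 7.3 |
| 25.0 | 21.9 | 8.3 |
| 30.0 | 27.1 | 11.4 |
| 40.0 | 34.8 | 12.9 |

(scatter of a reading: 1 percentage point)

- coupling partner is single-handed; left-handed substrate and right-handed substrate are mirror images of each other, charged as a racemate, each of them at the stated concentration
- given per volume of solution although it is solid: solid reagent
- at the start none of the solid reagent is in solution
- an excess is the difference of the two amounts in percent of their sum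
- the earlier runs do not show what temperature does; that part of a forecast is a guess
- an excess is below zero if the other one leads
- the handed part of coupling partner does not stay in what it makes, so the products of the two hands are mirror images too

1. the flask with the highest excess of left-handed product over right-handed product ("all alike" if they lie within 1.5 percentage points) (Friday's / Wednesday's / Monday's / all alike)
2. excess of left-handed product over right-handed product at the end, Friday's
3. excess of left-handed product over right-handed product at the end, Wednesday's
4. excess of left-handed product over right-handed product at the end, Monday's

Two hands that stay apart and keep one ratio of rate constants hold this factor constant at every conversion, but at 20.0 min the red run gave 2.52, so with the later reading higher, I reckoned that substrate was crossing between the hands and that the excess would hold instead of falling. The last red reading gives an excess of 45.9%, a reading with its scatter, which I would carry to Friday's flask at the same 70 °C, while what the colder temperature does in the other two flasks stayed a guess. The forecast differs, with 43% for Friday's, 44% for Wednesday's and 46% for Monday's, its choice for the highest, on the ground that “the substrate hands probably interconvert quickly”.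

Friday's flask ended at 39.6%, Wednesday's at 39.4% and Monday's at 43.5%, the highest.

    solid reagent ⇌ coupling partner, rate k1*(cs1 - [coupling partner]) while solid is left; crystals form when [coupling partner] > cs1 (solubility = 0.730 M, k = 0.00100 s⁻¹)
    coupling partner + left-handed substrate → left-handed product (k = 2.70 × 10⁻⁴ M⁻¹ s⁻¹, Ea = 74.0 kJ mol⁻¹)
    coupling partner + right-handed substrate → right-handed product (k = 8.60 × 10⁻⁵ M⁻¹ s⁻¹, Ea = 81.0 kJ mol⁻¹)
    right-handed substrate ⇌ achiral form (K = 0.430, k = 2.20 × 10⁻⁴ s⁻¹, Ea = 98.0 kJ mol⁻¹, ΔH = −5.00 kJ mol⁻¹)
    left-handed substrate ⇌ achiral form (K = 0.430, k = 2.20 × 10⁻⁴ s⁻¹, Ea = 98.0 kJ mol⁻¹, ΔH = −5.00 kJ mol⁻¹)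
    (constants at 40 °C)

Monday's flask stood 3.9 percentage points above Friday's at 2.0 h, but read at 5.0 h it gives 39.6%, 0.078 points from Friday's value at 2.0 h and inside the margin of 1.5 points. With the factor 3.99 and the hands apart, the 5.1% of left-handed substrate left in Friday's flask would go with 47.4% of right-handed substrate, and 5.3% stood there. In Wednesday's flask, which stood at 40 °C until 80 min, the factor read at 70 °C, taken over as it stands, would pair the 12% left of the left-handed substrate with 58.8%, and 13% of the right-handed substrate stood there.

The data were generated by integration with constants of no real substance; scatter was added.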